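## Retrosynthetic overview

1. The hydroxy‑p‑quinone (ring C) is unveiled last from a 11,12,14‑trimethoxyarene (oxidative demethylation, then O‑12 demethylation); the C‑1 carbinol comes from a C‑1 ketone.
2. Ring B is formed last, by C10=C20 (aldol condensation of the ring‑A ketone with a benzaldehyde) and C7–C8 (acetal‑initiated Friedel–Crafts closure that leaves the C6=C7 enol lactone).
3. The γ‑lactone and both ring‑fusion stereocentres (C‑4, C‑5) come from one amine‑catalysed desymmetrising intramolecular Michael addition of a 2‑oxoethyl ester onto a prochiral 4‑methylcyclohexa‑2,5‑dienone‑4‑carboxylate; the surviving C2=C3 enone leaves C‑10 as the only enolisable position.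
4. Fragments: the dienone ester from benzoic acid; 4‑isopropyl‑2,3,5‑trimethoxybenzaldehyde from 1,2,4‑trimethoxybenzene.
5. Ring order: ring A (carbocycle from benzoic acid) → lactone → arene (future ring C) attached → ring B → quinone.

Convention: locants C‑1 … C‑20 are the icetexane locants of the target; with them the target is (1R,4S,5R), with Me‑18 cis to H‑5 and 1‑OH cis to C‑6.
In step 5, the enantiomer of the prolinol silyl ether that gives the (4S,5R) series is meant.

## Route

Step 1
Reactants: 1 benzoic acid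
Product: 3 1-methylcyclohexa-2,5-diene-1-carboxylic acid, via dilithium ene-diolate 2 (not isolated)
Conditions: Li (3.2 equiv), NH3(l)/THF, −78 °C; MeI, −78 → 20 °C; aq. HCl
Reagents that add atoms: iodomethane, CI
Why: Birch reductive alkylation: dissolving‑metal reduction gives the 1,4‑dihydro ene‑diolate, which is C‑methylated at the carboxyl‑bearing carbon; the product is achiral.

Step 2
Reactants: 3 1-methylcyclohexa-2,5-diene-1-carboxylic acid
Product: 4 allyl 1-methylcyclohexa-2,5-diene-1-carboxylate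
Conditions: K2CO3, allyl bromide, DMF, 25 °C
Reagents that add atoms: allyl bromide, C=CCBr
Why: Carboxylate O‑alkylation (SN2) installs the two carbons that become C‑6 and C‑7 and keeps the acid esterified, since the free dienone acid of the next stage would decarboxylate to p‑cresol.

Step 3
Reactants: 4 allyl 1-methylcyclohexa-2,5-diene-1-carboxylate
Product: 5 allyl 1-methyl-4-oxocyclohexa-2,5-diene-1-carboxylate
Conditions: Rh2(cap)4 (1 mol %), t-BuOOH (70 % aq., 5 equiv), K2CO3 (0.5 equiv), CH2Cl2, 25 °C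
Reagents that add atoms: tert-butyl hydroperoxide, CC(C)(C)OO
Why: Bis‑allylic C–H oxidation (metal/TBHP allylic oxidation) converts the doubly allylic CH2, the weakest C–H bond, into the cross‑conjugated dienone carbonyl; the product is prochiral.

Step 4
Reactants: 5 allyl 1-methyl-4-oxocyclohexa-2,5-diene-1-carboxylate
Product: 7 2-oxoethyl 1-methyl-4-oxocyclohexa-2,5-diene-1-carboxylate, via ozonide 6 (not isolated)
Conditions: O3, CH2Cl2, −78 °C (Sudan III end point); PPh3, −78 → 20 °C; used crude
Reagents that add atoms: ozone, [O-][O+]=O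
Why: Ozonolysis with reductive work‑up cleaves the electron‑rich terminal alkene much faster than the electron‑poor dienone C=C bonds and gives the α‑acyloxy aldehyde.

Step 5
Reactants: 7 2-oxoethyl 1-methyl-4-oxocyclohexa-2,5-diene-1-carboxylate
Product: 9 (3R,3aR,7aS)-3-(dimethoxymethyl)-7a-methyl-3a,4-dihydro-2-benzofuran-1,5(3H,7aH)-dione, via aldehyde lactone 8 (not isolated)
Conditions: α,α-diphenylprolinol TMS ether (20 mol %; enantiomer chosen for the (3R,3aR,7aS)-lactone), PhCO2H (20 mol %), CHCl3, 4 °C; then HC(OMe)3, p-TsOH (0.3 equiv), MeOH, 0 °C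
Reagents that add atoms: trimethyl orthoformate, COC(OC)OC
Why: Proposed new method: the aldehyde of 7 forms an (E)‑enamine whose β‑carbon (C‑6, bearing the ester oxygen) adds 5‑exo‑trig to the β‑carbon (C‑5) of one of the two enantiotopic enones, the shielded face of the catalyst deciding which arm reacts, so the quaternary C‑4 and C‑5 are set together and the new γ‑lactone can only be cis‑fused (the C‑6 centre is lost later), the new elements being an α‑acyloxy‑aldehyde donor and an ester tether that must reach its s‑cis rotamer; the closest known reaction type is the secondary‑amine‑catalysed intramolecular aldehyde‑to‑enone Michael desymmetrisation of 4,4‑disubstituted cyclohexadienones with all‑carbon tethers, and the labile aldehyde is trapped in the same flask as its dimethyl acetal.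

Step 6
Reactants: 10 1,2,4-trimethoxybenzene
Product: 12 2-(2,3,6-trimethoxyphenyl)propan-2-ol, via aryllithium 11 (not isolated)
Conditions: n-BuLi, THF, 0 °C; acetone, −78 → 20 °C; H2O
Reagents that add atoms: acetone, CC(C)=O
Why: Directed ortho‑metalation at the C–H flanked by two methoxy groups, followed by 1,2‑addition to acetone.

Step 7
Reactants: 12 2-(2,3,6-trimethoxyphenyl)propan-2-ol
Product: 13 2-isopropyl-1,3,4-trimethoxybenzene
Conditions: Et3SiH, CF3CO2H, CH2Cl2, 0 °C
Reagents that add atoms: none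
Why: Ionic hydrogenation: the tertiary benzylic cation stabilised by the electron‑rich ring is reduced by silane hydride transfer.

Step 8
Reactants: 13 2-isopropyl-1,3,4-trimethoxybenzene
Product: 15 4-isopropyl-2,3,5-trimethoxybenzaldehyde, via aryllithium 14 (not isolated)
Conditions: n-BuLi, TMEDA, Et2O, 0 → 20 °C; DMF, −78 → 20 °C; H2O
Reagents that add atoms: N,N-dimethylformamide, CN(C)C=O
Why: Directed ortho‑metalation/formylation at the C–H next to the 1,2‑dimethoxy unit (future C‑9), since the other ring C–H is para to a methoxy group and therefore less acidic; that second C–H (future C‑8) is the most nucleophilic site and is kept for step 10.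

Step 9
Reactants: 9 (3R,3aR,7aS)-3-(dimethoxymethyl)-7a-methyl-3a,4-dihydro-2-benzofuran-1,5(3H,7aH)-dione; 15 4-isopropyl-2,3,5-trimethoxybenzaldehyde
Product: 19 (3R,3aR,7aS)-lactone acetal carrying the (E)-arylmethylidene group at C-10, via lithium dienolate 16 (not isolated), via lithium aldolate 17 (not isolated), via mesylate 18 (not isolated)
Conditions: LiHMDS, THF, −78 °C; 15; MsCl, −78 → 0 °C; DBU, 20 °C
Reagents that add atoms: none
Why: Directed aldol addition then E1cB elimination (Claisen–Schmidt‑type condensation): C‑10 is the only enolisable position because C‑2 is vinylic and C‑4 quaternary, and elimination gives the (E)‑alkene with the aryl group on the C‑5 side, as ring B needs; no existing stereocentre is touched.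

Step 10
Reactants: 19 (3R,3aR,7aS)-lactone acetal carrying the (E)-arylmethylidene group at C-10
Product: 21 (4S,5R)-11,12,14-trimethoxy-1-oxoicetexa-2,6,8,10(20),11,13-hexaen-19,6-olide, via cyclic benzylic methyl ether 20 (not isolated)
Conditions: BF3·OEt2 (3 equiv), CH2Cl2, −40 → 0 °C
Reagents that add atoms: none
Why: Bradsher‑type cyclisation (intramolecular Friedel–Crafts alkylation): the acetal‑derived oxocarbenium ion at C‑7 is attacked by the only free arene position (C‑8, para to OMe) to close the seven‑membered ring, then the benzylic ether ionises and loses H‑6, the only β‑hydrogen, so the double bond forms regiospecifically as the C6=C7 enol lactone with C‑4 and C‑5 untouched.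

Step 11
Reactants: 21 (4S,5R)-11,12,14-trimethoxy-1-oxoicetexa-2,6,8,10(20),11,13-hexaen-19,6-olide
Product: 22 (4S,5R)-11,12,14-trimethoxy-1-oxoicetexa-6,8,10(20),11,13-pentaen-19,6-olide
Conditions: H2 (1 atm), RhCl(PPh3)3 (10 mol %), PhH/EtOH, 20 °C
Reagents that add atoms: none
Why: Chemoselective homogeneous hydrogenation: Wilkinson's catalyst reduces the unhindered cis‑disubstituted C2=C3 of a cross‑conjugated dienone and leaves the trisubstituted C10=C20 and C6=C7 bonds, as known for steroidal 1,4‑dien‑3‑ones.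

Step 12
Reactants: 22 (4S,5R)-11,12,14-trimethoxy-1-oxoicetexa-6,8,10(20),11,13-pentaen-19,6-olide
Product: 23 (1R,4S,5R)-1-hydroxy-11,12,14-trimethoxyicetexa-6,8,10(20),11,13-pentaen-19,6-olide
Conditions: NaBH4, CeCl3·7H2O, MeOH/THF, −78 °C
Reagents that add atoms: none
Why: Luche 1,2‑reduction: the small hydride attacks C‑1 from the α face, anti to the C5–C6 bond (axial attack), giving the equatorial 1β‑alcohol, i.e. (1R), cis to the lactone.

Step 13
Reactants: 23 (1R,4S,5R)-1-hydroxy-11,12,14-trimethoxyicetexa-6,8,10(20),11,13-pentaen-19,6-olide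
Product: 24 (1R,4S,5R)-1-hydroxy-12-methoxy-11,14-dioxoicetexa-6,8,10(20),12-tetraen-19,6-olide
Conditions: (NH4)2Ce(NO3)6 (2.6 equiv), MeCN/H2O 4:1, 0 °C, 15 min
Reagents that add atoms: water, O
Why: CAN oxidative demethylation of the para‑dimethoxy pair (C‑11/C‑14) gives the p‑quinone, the 12‑OMe remaining as a vinylogous ester; the short, cold reaction spares the allylic alcohol and the enol lactone.

Step 14
Reactants: 24 (1R,4S,5R)-1-hydroxy-12-methoxy-11,14-dioxoicetexa-6,8,10(20),12-tetraen-19,6-olide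
Product: 25 target
Conditions: BCl3 (3 equiv), CH2Cl2, −78 → −20 °C; pH 7 buffer
Reagents that add atoms: none
Why: Chelation‑assisted Lewis‑acid O‑demethylation: boron bridges the C‑11 carbonyl and the 12‑OMe and chloride removes the methyl group, while the quinone disfavours ionisation of the allylic alcohol and protonation of the enol lactone.

## Compound list

1 | benzoic acid | OC(=O)c1ccccc1 | starting material
2 | dilithium (cyclohexa-2,5-dien-1-ylidene)methanediolate (not isolated) | [Li+].[Li+].[O-]C([O-])=C1C=CCC=C1 | intermediate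
3 | 1-methylcyclohexa-2,5-diene-1-carboxylic acid | CC1(C=CCC=C1)C(=O)O | intermediate
4 | allyl 1-methylcyclohexa-2,5-diene-1-carboxylate | CC1(C=CCC=C1)C(=O)OCC=C | intermediate
5 | allyl 1-methyl-4-oxocyclohexa-2,5-diene-1-carboxylate | CC1(C=CC(=O)C=C1)C(=O)OCC=C | intermediate
6 | (1,2,4-trioxolan-3-yl)methyl 1-methyl-4-oxocyclohexa-2,5-diene-1-carboxylate (ozonide, not isolated) | CC1(C=CC(=O)C=C1)C(=O)OCC2OCOO2 | intermediate
7 | 2-oxoethyl 1-methyl-4-oxocyclohexa-2,5-diene-1-carboxylate | CC1(C=CC(=O)C=C1)C(=O)OCC=O | intermediate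
8 | (3R,3aR,7aS)-7a-methyl-1,5-dioxo-1,3,3a,4,5,7a-hexahydro-2-benzofuran-3-carbaldehyde, cis-fused (not isolated) | O=C[C@@H]1OC(=O)[C@@]2(C)C=CC(=O)C[C@@H]12 | intermediate
9 | (3R,3aR,7aS)-3-(dimethoxymethyl)-7a-methyl-3a,4-dihydro-2-benzofuran-1,5(3H,7aH)-dione, cis-fused | COC(OC)[C@@H]1OC(=O)[C@@]2(C)C=CC(=O)C[C@@H]12 | intermediate
10 | 1,2,4-trimethoxybenzene | COc1ccc(OC)c(OC)c1 | starting material
11 | (2,3,6-trimethoxyphenyl)lithium (not isolated) | COc1ccc(OC)c(OC)c1[Li] | intermediate
12 | 2-(2,3,6-trimethoxyphenyl)propan-2-ol | COc1ccc(OC)c(OC)c1C(C)(C)O | intermediate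
13 | 2-isopropyl-1,3,4-trimethoxybenzene | COc1ccc(OC)c(OC)c1C(C)C | intermediate
14 | (4-isopropyl-2,3,5-trimethoxyphenyl)lithium (not isolated) | COc1cc([Li])c(OC)c(OC)c1C(C)C | intermediate
15 | 4-isopropyl-2,3,5-trimethoxybenzaldehyde | COc1cc(C=O)c(OC)c(OC)c1C(C)C | intermediate
16 | lithium cross-conjugated dienolate of 9 (O–C1=C10; not isolated) | COC(OC)[C@@H]1OC(=O)[C@@]2(C)C=CC(O[Li])=C[C@@H]12 | intermediate
17 | lithium aldolate of 9 and 15 (new centres at C-10 and C-20 unassigned; not isolated) | COC(OC)[C@@H]1OC(=O)[C@@]2(C)C=CC(=O)C(C(O[Li])c3cc(OC)c(C(C)C)c(OC)c3OC)[C@@H]12 | intermediate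
18 | methanesulfonate of the aldol (not isolated) | COC(OC)[C@@H]1OC(=O)[C@@]2(C)C=CC(=O)C(C(OS(C)(=O)=O)c3cc(OC)c(C(C)C)c(OC)c3OC)[C@@H]12 | intermediate
19 | (3R,3aR,7aS)-3-(dimethoxymethyl)-4-[(E)-(4-isopropyl-2,3,5-trimethoxyphenyl)methylidene]-7a-methyl-3a,4-dihydro-2-benzofuran-1,5(3H,7aH)-dione | COC(OC)[C@@H]1OC(=O)[C@@]2(C)C=CC(=O)/C(=C/c3cc(OC)c(C(C)C)c(OC)c3OC)[C@@H]12 | intermediate
20 | (4S,5R,6R)-7,11,12,14-tetramethoxy-1-oxoicetexa-2,8,10(20),11,13-pentaen-19,6-olide (C-7 unassigned; not isolated) | COc1c(C(C)C)c(OC)c2C(OC)[C@@H]3OC(=O)[C@@]4(C)C=CC(=O)C(=Cc2c1OC)[C@@H]34 | intermediate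
21 | (4S,5R)-11,12,14-trimethoxy-1-oxoicetexa-2,6,8,10(20),11,13-hexaen-19,6-olide | COc1c(C(C)C)c(OC)c2C=C3OC(=O)[C@@]4(C)C=CC(=O)C(=Cc2c1OC)[C@@H]34 | intermediate
22 | (4S,5R)-11,12,14-trimethoxy-1-oxoicetexa-6,8,10(20),11,13-pentaen-19,6-olide | COc1c(C(C)C)c(OC)c2C=C3OC(=O)[C@@]4(C)CCC(=O)C(=Cc2c1OC)[C@@H]34 | intermediate
23 | (1R,4S,5R)-1-hydroxy-11,12,14-trimethoxyicetexa-6,8,10(20),11,13-pentaen-19,6-olide | COc1c(C(C)C)c(OC)c2C=C3OC(=O)[C@@]4(C)CC[C@@H](O)C(=Cc2c1OC)[C@@H]34 | intermediate
24 | (1R,4S,5R)-1-hydroxy-12-methoxy-11,14-dioxoicetexa-6,8,10(20),12-tetraen-19,6-olide (12-O-methyl ether of the target) | CC(C)C1=C(OC)C(=O)C2=C(C=C3OC(=O)[C@@]4(C)CC[C@@H](O)C(=C2)[C@@H]34)C1=O | intermediate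
25 | target, (1R,4S,5R) in icetexane locants | CC(C)C1=C(O)C(=O)C2=C(C=C3OC(=O)[C@@]4(C)CC[C@@H](O)C(=C2)[C@@H]34)C1=O | target

## Step count and risks

Total: 14 steps. Longest linear sequence: 11 steps (1–5, then 9–14); the arene branch (6–8) joins at step 9.

**Step 5 (the proposed new desymmetrisation).** The ester tether has to reach its less favoured s‑cis rotamer, the donor is an α‑acyloxy aldehyde, and the sense and level of induction are untested. The fallback, by known reaction types, sets out from 7 and returns at 9. One enone is masked enantioselectively by a cinchona‑squaramide‑catalysed conjugate addition of thiophenol (sulfa‑Michael desymmetrisation; toluene, −40 °C), giving 2-oxoethyl 1-methyl-4-oxo-6-(phenylsulfanyl)cyclohex-2-ene-1-carboxylate F1 with C‑4 fixed. The lactone is then closed on the only enone left with an achiral amine salt (pyrrolidinium acetate, CHCl3, 25 °C; the ring must be cis‑fused), and the aldehyde is acetalised as in step 5 to the sulfide lactone acetal F2. Oxidation (mCPBA, CH2Cl2, −78 °C) gives the sulfoxide F3, and warming in toluene (80 °C, CaCO3) brings back the C2=C3 double bond by syn‑elimination, which gives 9.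

**Step 10 (seven‑membered Friedel–Crafts closure and elimination).** The oxocarbenium ion is flanked by an acyloxy group, the ring is seven‑membered, and the acid could also move the new double bond from C6=C7 to C5=C6. The fallback replaces the cationic closure by a halide/aldehyde coupling; it sets out from 15 (with 9) and returns at 21. Compound 15 is iodinated at its only free ring position (NIS, CF3CO2H, MeCN) to 2-iodo-4-isopropyl-3,5,6-trimethoxybenzaldehyde F4, which is condensed with 9 as in step 9 to the iodo dienone acetal F5. The acetal is hydrolysed (aq. CF3CO2H, CH2Cl2, 0 °C) to the iodo aldehyde F6. Ring B is closed by an intramolecular Nozaki–Hiyama–Kishi reaction (CrCl2, NiCl2 cat., DMF, 25 °C) to the cyclic benzylic alcohol F7, which is dehydrated (Burgess reagent, PhH, 50 °C) to 21.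

**Step 14 (O‑demethylation next to an enol lactone and an allylic alcohol).** BCl3 may attack the lactone or the carbinol. The fallback replaces dealkylation by substitution and hydrolysis; it sets out from 24 and returns at 25. Addition–elimination of dimethylamine (2 M in THF, 1.5 equiv, 0 °C) at the vinylogous ester gives the 12-(dimethylamino)quinone F8, whose vinylogous amide is hydrolysed with 1 M aq. HCl/THF at 25 °C to 25.

## Further compounds

F1 | step 5 | 2-oxoethyl 1-methyl-4-oxo-6-(phenylsulfanyl)cyclohex-2-ene-1-carboxylate (quaternary carbon as in 9; sulfide carbon unassigned) | O=CCOC(=O)[C@@]1(C)C(Sc2ccccc2)CC(=O)C=C1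
F2 | step 5 | 3-(dimethoxymethyl)-7a-methyl-7-(phenylsulfanyl)hexahydro-2-benzofuran-1,5-dione (cis-fused; ring-fusion centres as in 9) | COC(OC)[C@@H]1OC(=O)[C@@]2(C)C(Sc3ccccc3)CC(=O)C[C@@H]12
F3 | step 5 | 3-(dimethoxymethyl)-7a-methyl-7-(phenylsulfinyl)hexahydro-2-benzofuran-1,5-dione | COC(OC)[C@@H]1OC(=O)[C@@]2(C)C(S(=O)c3ccccc3)CC(=O)C[C@@H]12
F4 | step 10 | 2-iodo-4-isopropyl-3,5,6-trimethoxybenzaldehyde | O=Cc1c(I)c(OC)c(C(C)C)c(OC)c1OC
F5 | step 10 | (3R,3aR,7aS)-3-(dimethoxymethyl)-4-[(E)-(2-iodo-4-isopropyl-3,5,6-trimethoxyphenyl)methylidene]-7a-methyl-3a,4-dihydro-2-benzofuran-1,5(3H,7aH)-dione | COC(OC)[C@@H]1OC(=O)[C@@]2(C)C=CC(=O)/C(=C/c3c(I)c(OC)c(C(C)C)c(OC)c3OC)[C@@H]12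
F6 | step 10 | (3R,3aR,7aS)-4-[(E)-(2-iodo-4-isopropyl-3,5,6-trimethoxyphenyl)methylidene]-7a-methyl-1,5-dioxo-1,3,3a,4,5,7a-hexahydro-2-benzofuran-3-carbaldehyde | O=C[C@@H]1OC(=O)[C@@]2(C)C=CC(=O)/C(=C/c3c(I)c(OC)c(C(C)C)c(OC)c3OC)[C@@H]12
F7 | step 10 | (4S,5R,6R)-7-hydroxy-11,12,14-trimethoxy-1-oxoicetexa-2,8,10(20),11,13-pentaen-19,6-olide (C-7 unassigned) | COc1c(C(C)C)c(OC)c2C(O)[C@@H]3OC(=O)[C@@]4(C)C=CC(=O)C(=Cc2c1OC)[C@@H]34
F8 | step 14 | (1R,4S,5R)-12-(dimethylamino)-1-hydroxy-11,14-dioxoicetexa-6,8,10(20),12-tetraen-19,6-olide | CC(C)C1=C(N(C)C)C(=O)C2=C(C=C3OC(=O)[C@@]4(C)CC[C@@H](O)C(=C2)[C@@H]34)C1=O
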